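From the early times on, the amber run differs from the green run in its charge by the target added at the start, so I read the small thing, the fate of that added target, from the difference between the two runs.

in all of them: free catalyst 12.0 mM
- green: starting material 150 mM; coupling partner 165 mM
- red: starting material 90.0 mM; coupling partner 105 mM
- amber: starting material 150 mM; coupling partner 165 mM; target 45.0 mM
- blue: starting material 150 mM; coupling partner 660 mM; time 34 min

| run | time / min | [target] / mM |
|---|---|---|
| green run | 1.5 | 3.1 |
| green run | 4.6 | 25.9 |
| green run | 8.8 | 43.0 |
| green run | 14 | 63.8 |
| green run | 20 | 77.2 |
| green run | 27 | 89.0 |
| green run | 34 | 102.2 |
| red run | 1.5 | 4.9 |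
| red run | 4.6 | 16.2 |
| red run | 8.8 | 27.7 |
| red run | 14 | 41.0 |
| red run | 20 | 46.3 |
| red run | 27 | 54.5 |
| red run | 34 | 58.8 |
| amber run | 1.5 | 52.5 |
| amber run | 4.6 | 68.5 |
| amber run | 8.8 | 81.4 |
| amber run | 14 | 102.0 |
| amber run | 20 | 114.0 |
| amber run | 27 | 123.3 |
| amber run | 34 | 128.3 |

(standard deviation of a reading: 2 mM)

- Overall: starting material + coupling partner -> target, with free catalyst as catalyst.
- Constant volume, constant temperature.
- The analysis sees a species whether free or bound.
- "The second partner" is coupling partner.

1. target in the blue run at 34 min, as a share of the starting material charged
2. which of these the readings show (an uncatalysed path runs beside / the second partner is lost in pairs / the product decays / nothing beyond the main steps / the substrate is lost by itself)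

I build the blue run one process at a time. With the main step by itself, I take the starting material, the limiting reagent, as turned in full by 34 min, which gives my first figure of 100%.

Next comes a loss of target. Let G be amber minus green at equal time. Both runs share their charges of starting material and coupling partner, so a side path on either appears in both and largely cancels in G. Over the last three readings, at mean time t:

G = 32.4 mM, t = 27.0 min

G has shrunk from the added charge by 12.6 mM, more than its scatter of 1.63 mM. So I read the target as decaying, and define the fading constant k_d, the first-order rate at which target already present disappears:

k_d = ln(added target / G) / t = 0.0122 /min

Target formed evenly over a run has a mean age of half the run, so the kept share at 34 min is: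

exp(−k_d × time / 2) = 81.3%

This brings my figure for the blue run to 81.3%.

The rest is the catalyst cycle. Green and red change starting material and coupling partner together, so the readings don't separate the effect of 660 mM of partner. I add no number for it and regard my figure as leaning high.

The forecast differs: 96% and nothing beyond the main steps, on the ground that its envelope “covers all three runs roughly, with no need for a side loss, background path or decay”.

The blue run gives 67.2%, and the readings show the product decays.

    free catalyst + starting material → catalyst-substrate complex (4.830 /M/min)
    catalyst-substrate complex + coupling partner → loaded catalyst (24.36 /M/min)
    loaded catalyst → target + free catalyst (5.130 /min)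
    target → decomposed product (0.01032 /min)

The blue run proves the reason: with the decay step it reaches 67.2%, and without it 83.4%, a difference of 16 percentage points and 49% of what is missing. Applying the kept share 81.3% to the decay-free figure gives 67.8% for the blue run.

(The runs come from a simulation from invented constants.)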